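Full exchange asks 2 incoming ligands of every starting complex, and this flask is charged 0.900 equiv. So I reckon by the ligand cover, the charge in equivalents divided by those 2, which is the share of all possible exchanges that the charge can pay for: 0.450. Leaving aside any ligand lost to decomposition product, cover 1 is the crossing: under it, incoming ligand is the limiting reagent, and over it, starting complex ends first.

| setting | Thursday's | Sunday's | flask |
|---|---|---|---|
| starting complex | 0.35 M | 0.35 M | 0.35 M |
| incoming ligand | 0.45 equiv | 1.8 equiv | 0.900 equiv |
| remark | run made earlier | run made earlier |  |
| time |  |  | 15 d |

| run | time / d | starting complex / % | complex with two exchanged / % |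
|---|---|---|---|
| Thursday's | 1.67 | 73.3 | 7.9 |
| Thursday's | 4.00 | 67.6 | 11.9 |
| Thursday's | 8.00 | 66.8 | 12.2 |
| Thursday's | 12.0 | 67.1 | 12.4 |
| Sunday's | 3.00 | 19.2 | 68.7 |
| Sunday's | 6.00 | 12.1 | 78.5 |
| Sunday's | 10.0 | 9.1 | 82.7 |
| Sunday's | 12.0 | 9.4 | 84.9 |

(standard deviation of a reading: 0.5 percentage points)

- what may be going on: incoming ligand -> decomposition product; complex with one exchanged + incoming ligand -> leaving ligand + complex with two exchanged; starting complex + incoming ligand -> leaving ligand + complex with one exchanged
- the reaction counts as stopped when no species that holds the starting complex changes by six tenths of a point or more over the second half of the time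

* at 15 d, what has stopped the reaction, if anything has (all of the starting complex has reacted / forward and back rates have come level / it is still moving / the incoming ligand has run out first)
* share of the starting complex used up at 15 d
* complex with two exchanged at 15 d, in percent of the starting complex charged
* complex with one exchanged at 15 d, in percent of the starting complex charged

I take c as a share of the starting complex charged, with c(complex with one exchanged) as the remainder. Ligand spent per starting complex is then c(complex with one exchanged) plus 2 c(complex with two exchanged).

Counted in percent of the starting complex charged, Thursday's last row, at cover 0.225, has spent 45.3% of a ligand charge of 45.0%, and c(starting complex) reads 66.8% and then 67.1%, so that run has stopped. On the same count, Sunday's last row, at cover 0.900, has spent 176% of a ligand charge of 180%, and c(complex with two exchanged) still moves from 82.7% to 84.9%. This flask's cover lies between them, so I expect incoming ligand to end first.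

The split needs one more number. I try consecutive steps with a selectivity factor of 2.3. On Thursday's last c(starting complex) they give 20.9% of complex with one exchanged, against 20.5% by remainder. That curve peaks at 22.9%. The balance then leaves c(starting complex) at 43.5%, where the curve gives 22.1%. I therefore commit to 56.0% conversion and 34.0% of complex with two exchanged.

The forecast says the incoming ligand has run out first, with 55.5% conversion, 33.7% of complex with two exchanged and 21.8% of complex with one exchanged, “the ligand is gone by about 8 days”; its conversion lies 0.56 percentage points below mine.

The flask gives this: the incoming ligand has run out first, with 55.6% conversion, 33.9% of complex with two exchanged and 21.8% of complex with one exchanged.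

    incoming ligand → decomposition product (k = 1.92 × 10⁻⁴ h⁻¹)
    complex with one exchanged + incoming ligand → leaving ligand + complex with two exchanged (k = 0.220 M⁻¹ h⁻¹)
    starting complex + incoming ligand → leaving ligand + complex with one exchanged (k = 0.0930 M⁻¹ h⁻¹)

Incoming ligand stands at 0% at 15.0 d. The exchanges done come to 0.448 of those possible, against the cover of 0.450. A neighbouring flask with 3.60 equiv has cover 1.80, which is past the crossing, and the cover leaves a surplus of 44.4% of its ligand. That flask ends with starting complex at 0%, decomposition product at 0.0392 M and incoming ligand at 41.3% of its own charge.

(The earlier runs and the new flask were computed on assumed constants, noise included.)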